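**Plan**

- Retrosynthesis: the C4–C4a bond of the chroman is cut and C4 is returned to the oxygen-bearing carbon C8a. This turns the dihydropyran ring (O1, C2, C3, C4, C4a, C8a) into the five-membered oxolane of a 1-oxaspiro[4.5]deca-6,9-dien-8-one. Next the O1–C(spiro) bond is cut (oxidative dearomatisation), then the aryl–CH2 bond (B-alkyl Suzuki–Miyaura coupling), leaving 4-bromo-2,3,6-trimethylphenol and (R)-geranyllinalool, which is traced to (E,E,E)-geranylgeraniol.
- Enabling feature: O1 and C4 sit on the neighbouring ring carbons C8a and C4a, C8a lies para to the C6 hydroxyl, and C4a is the one ring carbon left unsubstituted in 2,3,6-trimethylphenol. A para-quinol ether carrying both O1 and C4 on the para carbon can therefore relax only by a 1,2-shift of C4 onto that CH, with rearomatisation.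
- Forward: the side chain with its tertiary carbinol is joined to the purchased benzene ring, the oxolane closes by 5-exo capture of the oxidised phenol, and the oxolane is then enlarged to the dihydropyran while the aromatic ring and the C6 hydroxyl are restored.
- Stereochemistry: C2 is set as C3 of the epoxide in a Sharpless asymmetric epoxidation with D-(−)-diethyl tartrate and is carried on as a tertiary carbinol whose C–O bond is never broken. The two (E) alkenes of the chain come from geranylgeraniol.

Key step: step 10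

Remark: the spiro carbon of 12 should form as both epimers; it is not a stereocentre of the target, so 12 is used as the mixture and its SMILES leaves that centre undefined.

**Route**

Step 1
Reactants: 1 (2E,6E,10E)-geranylgeraniol
Product: 2 [(2R,3R)-3-methyl-3-[(3E,7E)-4,8,12-trimethyltrideca-3,7,11-trien-1-yl]oxiran-2-yl]methanol
Conditions: Ti(OiPr)4 (10 mol %), D-(−)-diethyl tartrate (12 mol %), t-BuOOH (2 equiv, in decane), 4 Å MS, CH2Cl2, −20 °C
Reagents that add atoms: tert-butyl hydroperoxide, CC(C)(C)OO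
Why: Sharpless asymmetric epoxidation, in which the titanium–tartrate catalyst epoxidises only the allylic alcohol alkene and D-(−)-diethyl tartrate should deliver oxygen to the face that gives the (2R,3R) epoxide, fixing the future C2 of the chroman.

Step 2
Reactants: 2 [(2R,3R)-3-methyl-3-[(3E,7E)-4,8,12-trimethyltrideca-3,7,11-trien-1-yl]oxiran-2-yl]methanol
Product: 3 (2S,3R)-2-(iodomethyl)-3-methyl-3-[(3E,7E)-4,8,12-trimethyltrideca-3,7,11-trien-1-yl]oxirane
Conditions: PPh3, imidazole, I2, Et2O/MeCN (3:1), 0 °C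
Reagents that add atoms: iodine, [I][I]
Why: Appel-type iodination of the primary alcohol runs under buffered, non-acidic conditions that should leave the trisubstituted epoxide and the three alkenes untouched (the descriptor at C2 changes only because iodine outranks oxygen).

Step 3
Reactants: 3 (2S,3R)-2-(iodomethyl)-3-methyl-3-[(3E,7E)-4,8,12-trimethyltrideca-3,7,11-trien-1-yl]oxirane
Product: 4 (3R,6E,10E)-3,7,11,15-tetramethylhexadeca-1,6,10,14-tetraen-3-ol [(R)-geranyllinalool]
Conditions: Zn dust, AcOH (2 equiv), EtOH, 0 °C → rt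
Reagents that add atoms: none
Why: Zinc insertion into the C–I bond followed by β-elimination of the epoxide oxygen (reductive ring opening of a 2,3-epoxy iodide) should give the tertiary allylic alcohol, and because the C3–O bond is not broken the configuration is kept.

Step 4
Reactants: 4 (3R,6E,10E)-3,7,11,15-tetramethylhexadeca-1,6,10,14-tetraen-3-ol
Product: 5 triethyl{[(3R,6E,10E)-3,7,11,15-tetramethylhexadeca-1,6,10,14-tetraen-3-yl]oxy}silane
Conditions: Et3SiOTf, 2,6-lutidine, CH2Cl2, −78 → 0 °C
Reagents that add atoms: triethylsilyl trifluoromethanesulfonate, CC[Si](CC)(CC)OS(=O)(=O)C(F)(F)F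
Why: A silyl triflate with a hindered pyridine base silylates tertiary alcohols, and the ether keeps the hydroxyl from binding boron in step 7.

Step 5
Reactants: 6 2,3,6-trimethylphenol
Product: 7 4-bromo-2,3,6-trimethylphenol
Conditions: NBS (1.0 equiv), MeCN, 0 °C → rt
Reagents that add atoms: N-bromosuccinimide, O=C1CCC(=O)N1Br
Why: Electrophilic aromatic bromination should go to C4, para to the hydroxyl and the more activated of the two free ring positions.

Step 6
Reactants: 7 4-bromo-2,3,6-trimethylphenol
Product: 8 (4-bromo-2,3,6-trimethylphenoxy)(tert-butyl)dimethylsilane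
Conditions: TBSCl, imidazole, DMF, 40 °C
Reagents that add atoms: tert-butyldimethylsilyl chloride, CC(C)(C)[Si](C)(C)Cl
Why: Imidazole-promoted silylation masks the acidic phenol, which as its phenoxide would retard oxidative addition in step 7.

Step 7
Reactants: 5 triethyl{[(3R,6E,10E)-3,7,11,15-tetramethylhexadeca-1,6,10,14-tetraen-3-yl]oxy}silane; 8 (4-bromo-2,3,6-trimethylphenoxy)(tert-butyl)dimethylsilane
Product: 10 tert-butyldimethyl{2,3,6-trimethyl-4-[(3R,6E,10E)-3,7,11,15-tetramethyl-3-(triethylsilyloxy)hexadeca-6,10,14-trien-1-yl]phenoxy}silane, via alkylborane 9 (not isolated)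
Conditions: 9-BBN (1.3 equiv), THF, 0 °C → rt; then 8, PdCl2(dppf) (5 mol %), aq K3PO4 (3 equiv), DMF, 60 °C
Reagents that add atoms: none
Why: 9-BBN should add anti-Markovnikov to the monosubstituted vinyl group only, and B-alkyl Suzuki–Miyaura coupling of the primary alkylborane with the aryl bromide at zerovalent palladium forms the aryl–CH2 bond without touching the stereocentre or the trisubstituted alkenes.

Step 8
Reactants: 10 tert-butyldimethyl{2,3,6-trimethyl-4-[(3R,6E,10E)-3,7,11,15-tetramethyl-3-(triethylsilyloxy)hexadeca-6,10,14-trien-1-yl]phenoxy}silane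
Product: 11 4-[(3R,6E,10E)-3-hydroxy-3,7,11,15-tetramethylhexadeca-6,10,14-trien-1-yl]-2,3,6-trimethylphenol
Conditions: Bu4NF (3 equiv), THF, 0 °C → rt, argon
Reagents that add atoms: none
Why: Fluoride should cleave the aryl and the tertiary alkyl silyl ether in one operation (desilylation).

Step 9
Reactants: 11 4-[(3R,6E,10E)-3-hydroxy-3,7,11,15-tetramethylhexadeca-6,10,14-trien-1-yl]-2,3,6-trimethylphenol
Product: 12 (2R,5RS)-2,6,7,9-tetramethyl-2-[(3E,7E)-4,8,12-trimethyltrideca-3,7,11-trien-1-yl]-1-oxaspiro[4.5]deca-6,9-dien-8-one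
Conditions: PhI(OAc)2 (1.05 equiv), (CF3)2CHOH/CH2Cl2 (1:4), −20 → 0 °C
Reagents that add atoms: none
Why: Oxidative dearomatisation with a trivalent iodine reagent makes the para carbon electrophilic after ligand exchange and loss of iodobenzene, and the tethered tertiary hydroxyl should capture it by 5-exo closure to the spiro-oxolane, whose spiro centre forms without control and is erased in step 10.

Step 10
Reactants: 12 (2R,5RS)-2,6,7,9-tetramethyl-2-[(3E,7E)-4,8,12-trimethyltrideca-3,7,11-trien-1-yl]-1-oxaspiro[4.5]deca-6,9-dien-8-one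
Product: 13 (2R)-2,5,7,8-tetramethyl-2-[(3E,7E)-4,8,12-trimethyltrideca-3,7,11-trien-1-yl]-3,4-dihydro-2H-chromen-6-ol (α-tocotrienol)
Conditions: BF3·OEt2 (0.2 equiv), CH2Cl2, −40 → 0 °C, argon; aq NaHCO3
Reagents that add atoms: none
Why: BF3 binds the C8 carbonyl oxygen of the cross-conjugated dienone and turns it into an oxido-arenium ion with positive charge at C6 and C10; C4 then shifts suprafacially from the spiro carbon C5 to C10, the only charged carbon that bears hydrogen, and loss of that proton gives the aromatic chroman-6-ol and frees the acid, so the step is a catalytic isomerisation. The closest known reaction type is the acid-mediated dienone–phenol rearrangement in its para-quinol (quinol ether) form, in which carbon migrates and oxygen stays. No ring is closed from an open chain: the five-membered oxolane (O1, C2, C3, C4, C5) grows to the six-membered dihydropyran by this single [1,2]-alkyl shift, and the carbocycle is rearomatised. No stereocentre is made; C2 is a spectator whose four bonds are untouched, and the uncontrolled spiro centre C5 becomes the planar C8a, so both epimers of 12 converge on one product. The step needs carbon-over-oxygen migration, which the ring oxygen secures by stabilising the cation left at C5 as an oxocarbenium ion, and migration to C10 and not to the methyl-bearing C6, which is secured because only the C10 adduct can lose a proton while a shift to C6 is reversible. It also needs the carbonyl to be activated in preference to the tertiary C2–O1 ether and the three trisubstituted alkenes, which the higher Lewis basicity of the dienone oxygen, the sub-stoichiometric acid and the low temperature are expected to secure.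

**Compound list**

1 | (2E,6E,10E)-3,7,11,15-tetramethylhexadeca-2,6,10,14-tetraen-1-ol (geranylgeraniol) | CC(C)=CCC/C(C)=C/CC/C(C)=C/CC/C(C)=C/CO | starting material
2 | [(2R,3R)-3-methyl-3-[(3E,7E)-4,8,12-trimethyltrideca-3,7,11-trien-1-yl]oxiran-2-yl]methanol | CC(C)=CCC/C(C)=C/CC/C(C)=C/CC[C@@]1(C)O[C@@H]1CO | intermediate
3 | (2S,3R)-2-(iodomethyl)-3-methyl-3-[(3E,7E)-4,8,12-trimethyltrideca-3,7,11-trien-1-yl]oxirane | CC(C)=CCC/C(C)=C/CC/C(C)=C/CC[C@@]1(C)O[C@@H]1CI | intermediate
4 | (3R,6E,10E)-3,7,11,15-tetramethylhexadeca-1,6,10,14-tetraen-3-ol | CC(C)=CCC/C(C)=C/CC/C(C)=C/CC[C@@](C)(O)C=C | intermediate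
5 | triethyl{[(3R,6E,10E)-3,7,11,15-tetramethylhexadeca-1,6,10,14-tetraen-3-yl]oxy}silane | CC(C)=CCC/C(C)=C/CC/C(C)=C/CC[C@@](C)(O[Si](CC)(CC)CC)C=C | intermediate
6 | 2,3,6-trimethylphenol | Cc1ccc(C)c(O)c1C | starting material
7 | 4-bromo-2,3,6-trimethylphenol | Cc1cc(Br)c(C)c(C)c1O | intermediate
8 | (4-bromo-2,3,6-trimethylphenoxy)(tert-butyl)dimethylsilane | Cc1cc(Br)c(C)c(C)c1O[Si](C)(C)C(C)(C)C | intermediate
9 | 9-[(3S,6E,10E)-3,7,11,15-tetramethyl-3-(triethylsilyloxy)hexadeca-6,10,14-trien-1-yl]-9-borabicyclo[3.3.1]nonane (same geometry as 5; the descriptor changes because boron ranks below carbon) | CC(C)=CCC/C(C)=C/CC/C(C)=C/CC[C@@](C)(O[Si](CC)(CC)CC)CCB1C2CCCC1CCC2 | intermediate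
10 | tert-butyldimethyl{2,3,6-trimethyl-4-[(3R,6E,10E)-3,7,11,15-tetramethyl-3-(triethylsilyloxy)hexadeca-6,10,14-trien-1-yl]phenoxy}silane | CC(C)=CCC/C(C)=C/CC/C(C)=C/CC[C@@](C)(O[Si](CC)(CC)CC)CCc1cc(C)c(O[Si](C)(C)C(C)(C)C)c(C)c1C | intermediate
11 | 4-[(3R,6E,10E)-3-hydroxy-3,7,11,15-tetramethylhexadeca-6,10,14-trien-1-yl]-2,3,6-trimethylphenol | CC(C)=CCC/C(C)=C/CC/C(C)=C/CC[C@@](C)(O)CCc1cc(C)c(O)c(C)c1C | intermediate
12 | (2R,5RS)-2,6,7,9-tetramethyl-2-[(3E,7E)-4,8,12-trimethyltrideca-3,7,11-trien-1-yl]-1-oxaspiro[4.5]deca-6,9-dien-8-one | CC(C)=CCC/C(C)=C/CC/C(C)=C/CC[C@]1(C)CCC2(O1)C(C)=C(C)C(=O)C(C)=C2 | intermediate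
13 | (2R)-2,5,7,8-tetramethyl-2-[(3E,7E)-4,8,12-trimethyltrideca-3,7,11-trien-1-yl]-3,4-dihydro-2H-chromen-6-ol | CC(C)=CCC/C(C)=C/CC/C(C)=C/CC[C@]1(C)CCc2c(C)c(O)c(C)c(C)c2O1 | target

**Totals and risks**

Total step count: 10. Longest linear sequence: 8 steps (steps 1, 2, 3, 4, 7, 8, 9, 10).

Steps most likely to fail:

1. Step 10. The acid that triggers the 1,2-shift may also ionise the tertiary C2–O1 bond or start cationic cyclisation of the triene, or the shift may stall at the methyl-bearing carbon, so that material and configurational purity are lost. The fallback avoids acid and cations and forms the O1–C8a bond directly; it sets out from 8 and 5 and comes back at 13. Iodination of 8 at its only free ring position (N-iodosuccinimide, cat. CF3CO2H, MeCN) should give (4-bromo-3-iodo-2,5,6-trimethylphenoxy)(tert-butyl)dimethylsilane F1. Alkylborane 9, made from 5 as in step 7, is coupled selectively at the C–I bond (PdCl2(dppf), aq K3PO4, THF/DMF, rt) to give the ortho-bromo aryl silyl ether F2. The tertiary silyl ether is cleaved selectively (pyridinium p-toluenesulfonate, MeOH) to give the bromo alcohol F3. Intramolecular palladium-catalysed aryl ether formation (Pd(OAc)2, 2-(di-tert-butylphosphino)-1,1'-binaphthyl, Cs2CO3, toluene, 80 °C) closes the dihydropyran with the carbinol C–O bond intact and should give α-tocotrienol tert-butyldimethylsilyl ether F4. Bu4NF in THF then gives 13.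

2. Step 9. The oxidant may attack the electron-rich alkenes or the benzylic position (quinone methide formation), or external nucleophiles may capture the cation faster than the hindered hydroxyl. The fallback carries both ring oxygens from the start and closes the ring by ketalisation and reduction; it sets out from 5 and comes back at 13. Commercial 2,3,5-trimethylhydroquinone is methylated (Me2SO4, K2CO3, acetone) to 1,4-dimethoxy-2,3,5-trimethylbenzene F5 and brominated (Br2, CH2Cl2, 0 °C) to 1-bromo-2,5-dimethoxy-3,4,6-trimethylbenzene F6. Alkylborane 9 from 5 is coupled with F6 under the conditions of step 7 to give the dimethoxyarene silyl ether F7, and Bu4NF gives the tertiary alcohol F8. Oxidative demethylation ((NH4)2Ce(NO3)6, MeCN/H2O, 0 °C), which has precedent next to polyprenyl chains, should give the hydroxy quinone F9. With HC(OMe)3, MeOH and catalytic camphorsulfonic acid the tertiary hydroxyl adds to the neighbouring quinone carbonyl and the ring closes as the cyclic methyl ketal F10, again without breaking the carbinol C–O bond. Reduction with ascorbic acid (aq MeOH/THF), in the manner of tocopherone chemistry, expels methanol and gives 13.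

3. Step 7. Transmetalation of the hindered alkylborane may be slow, so that protodeboronation and reduction of the electron-rich aryl bromide win. The fallback replaces the palladium coupling by a substitution at a primary iodide; it sets out from 5 and 8 and comes back at 10. Alkylborane 9 is oxidised (NaOH, H2O2) to the primary alcohol F11, which is converted (PPh3, I2, imidazole) into the primary iodide F12. The aryl Grignard reagent F13, made from 8 (Mg, THF), is alkylated by F12 under Li2CuCl4 catalysis (THF, −20 → 0 °C) to give 10.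

**Further compounds**

F1 | step 10 | (4-bromo-3-iodo-2,5,6-trimethylphenoxy)(tert-butyl)dimethylsilane | Cc1c(I)c(Br)c(C)c(C)c1O[Si](C)(C)C(C)(C)C
F2 | step 10 | {4-bromo-2,5,6-trimethyl-3-[(3R,6E,10E)-3,7,11,15-tetramethyl-3-(triethylsilyloxy)hexadeca-6,10,14-trien-1-yl]phenoxy}(tert-butyl)dimethylsilane | CC(C)=CCC/C(C)=C/CC/C(C)=C/CC[C@@](C)(O[Si](CC)(CC)CC)CCc1c(Br)c(C)c(C)c(O[Si](C)(C)C(C)(C)C)c1C
F3 | step 10 | (3R,6E,10E)-1-[2-bromo-4-(tert-butyldimethylsilyloxy)-3,5,6-trimethylphenyl]-3,7,11,15-tetramethylhexadeca-6,10,14-trien-3-ol | CC(C)=CCC/C(C)=C/CC/C(C)=C/CC[C@@](C)(O)CCc1c(Br)c(C)c(C)c(O[Si](C)(C)C(C)(C)C)c1C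
F4 | step 10 | tert-butyldimethyl{[(2R)-2,5,7,8-tetramethyl-2-[(3E,7E)-4,8,12-trimethyltrideca-3,7,11-trien-1-yl]-3,4-dihydro-2H-chromen-6-yl]oxy}silane | CC(C)=CCC/C(C)=C/CC/C(C)=C/CC[C@]1(C)CCc2c(C)c(O[Si](C)(C)C(C)(C)C)c(C)c(C)c2O1
F5 | step 9 | 1,4-dimethoxy-2,3,5-trimethylbenzene | COc1cc(C)c(OC)c(C)c1C
F6 | step 9 | 1-bromo-2,5-dimethoxy-3,4,6-trimethylbenzene | COc1c(Br)c(C)c(OC)c(C)c1C
F7 | step 9 | {[(3R,6E,10E)-1-(2,5-dimethoxy-3,4,6-trimethylphenyl)-3,7,11,15-tetramethylhexadeca-6,10,14-trien-3-yl]oxy}triethylsilane | CC(C)=CCC/C(C)=C/CC/C(C)=C/CC[C@@](C)(O[Si](CC)(CC)CC)CCc1c(OC)c(C)c(C)c(OC)c1C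
F8 | step 9 | (3R,6E,10E)-1-(2,5-dimethoxy-3,4,6-trimethylphenyl)-3,7,11,15-tetramethylhexadeca-6,10,14-trien-3-ol | CC(C)=CCC/C(C)=C/CC/C(C)=C/CC[C@@](C)(O)CCc1c(OC)c(C)c(C)c(OC)c1C
F9 | step 9 | 2-[(3R,6E,10E)-3-hydroxy-3,7,11,15-tetramethylhexadeca-6,10,14-trien-1-yl]-3,5,6-trimethylcyclohexa-2,5-diene-1,4-dione | CC(C)=CCC/C(C)=C/CC/C(C)=C/CC[C@@](C)(O)CCC1=C(C)C(=O)C(C)=C(C)C1=O
F10 | step 9 | (2R,8aRS)-8a-methoxy-2,5,7,8-tetramethyl-2-[(3E,7E)-4,8,12-trimethyltrideca-3,7,11-trien-1-yl]-2,3,4,8a-tetrahydro-6H-chromen-6-one | CC(C)=CCC/C(C)=C/CC/C(C)=C/CC[C@]1(C)CCC2=C(C)C(=O)C(C)=C(C)C2(OC)O1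
F11 | step 7 | (3R,6E,10E)-3,7,11,15-tetramethyl-3-(triethylsilyloxy)hexadeca-6,10,14-trien-1-ol | CC(C)=CCC/C(C)=C/CC/C(C)=C/CC[C@@](C)(O[Si](CC)(CC)CC)CCO
F12 | step 7 | triethyl{[(3R,6E,10E)-1-iodo-3,7,11,15-tetramethylhexadeca-6,10,14-trien-3-yl]oxy}silane | CC(C)=CCC/C(C)=C/CC/C(C)=C/CC[C@@](C)(O[Si](CC)(CC)CC)CCI
F13 | step 7 | [4-(tert-butyldimethylsilyloxy)-2,3,5-trimethylphenyl]magnesium bromide | Cc1cc([Mg]Br)c(C)c(C)c1O[Si](C)(C)C(C)(C)C
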